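## Retrosynthetic overview
1. The target primary amide comes from hydration of the arylacetonitrile, carried out in the flask where the nitrile is formed.
2. Key disconnection ArCH2–C(=O)NH2. The benzylic carbon comes from an aldehyde C=O, and the carboxamide carbon is also a natural electrophile. The carboxamide carbon is therefore introduced as a carbanion, metallated tosylmethyl isocyanide. This masked H2N–C(=O)(−) supplies C and N and removes the aldehyde oxygen, so no benzyl halide and no cyanide are needed.
3. 3,5-Diiodo-4-methoxybenzaldehyde comes from O-methylation of catalogue 4-hydroxy-3,5-diiodobenzaldehyde.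
4. No ring is formed. The benzene ring is bought with both iodines in place.

Assumption: the target has no stereocentre or other stereogenic element, so it is one achiral compound and no enantiocontrol is needed.

## Route

Step 1
Reactants: 1 4-hydroxy-3,5-diiodobenzaldehyde
Product: 2 3,5-diiodo-4-methoxybenzaldehyde
Conditions: MeI (1.5 equiv), K2CO3 (2 equiv), DMF, rt to 40 °C, 12 h
Reagents that add atoms: iodomethane, CI
Why: Williamson ether synthesis (SN2 O-methylation), in which K2CO3 fully ionises the acidic 2,6-diiodophenol and the small electrophile MeI fits between the two iodines, while the non-enolisable aldehyde and the aryl iodides are inert; no stereocentre is created.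

Step 2
Reactants: 2 3,5-diiodo-4-methoxybenzaldehyde; 3 p-toluenesulfonylmethyl isocyanide (TosMIC)
Product: 6 2-(3,5-diiodo-4-methoxyphenyl)acetamide, via tosylvinylformamide 4 (not isolated), via arylacetonitrile 5 (not isolated)
Conditions: KOtBu (2.6 equiv), DME, −35 °C, add 3 (1.2 equiv), then 2, −55 °C, 1 h; MeOH, reflux, 20 min; 0 °C, 30% aq H2O2 (8 equiv, one of which the released sulfinate consumes), 0 °C to rt, 2 h; H2O, filter
Reagents that add atoms: TosMIC (compound 3, gives the carboxamide C and N), Cc1ccc(cc1)S(=O)(=O)C[N+]#[C-]; hydrogen peroxide (gives the amide O), OO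
Why: Van Leusen reductive cyanation telescoped into a Radziszewski hydration, in which the potassium carbanion of 3 (a masked carboxamide anion) adds to the electrophilic aldehyde carbon of 2 at low temperature, the adduct collapses to 4 with transfer of the aldehyde oxygen onto the isocyano carbon, methanolysis of the formyl group and loss of sulfinate give 5, and HOO− then adds to the nitrile much faster than hydroxide attacks the product amide, while the aryl iodides and the methyl ether tolerate alkoxide and alkaline peroxide at these temperatures; no stereocentre is created.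

## Compound list
1 | 4-hydroxy-3,5-diiodobenzaldehyde (achiral) | O=Cc1cc(I)c(O)c(I)c1 | starting material
2 | 3,5-diiodo-4-methoxybenzaldehyde (achiral) | COc1c(I)cc(C=O)cc1I | intermediate
3 | p-toluenesulfonylmethyl isocyanide, TosMIC (achiral) | Cc1ccc(cc1)S(=O)(=O)C[N+]#[C-] | starting material
4 | N-[2-(3,5-diiodo-4-methoxyphenyl)-1-(4-methylphenylsulfonyl)ethenyl]formamide, present as its N-potassium salt, E/Z mixture whose geometry is lost in the next stage | COc1c(I)cc(C=C(NC=O)S(=O)(=O)c2ccc(C)cc2)cc1I | intermediate
5 | 2-(3,5-diiodo-4-methoxyphenyl)acetonitrile (achiral) | COc1c(I)cc(CC#N)cc1I | intermediate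
6 | 2-(3,5-diiodo-4-methoxyphenyl)acetamide (achiral) | COc1c(I)cc(CC(N)=O)cc1I | target

## Summary
Total step count: 2
Longest linear sequence: 2

The route has only two steps. Step 2 is therefore entered twice below, once for each of its two independent risks.

**Risk 1: step 2, C–C bond formation (2 + 3 to 4).**
- Failure mode: the adduct may lose sulfinate and aromatise to the oxazole, which is the usual fate of aldehydes with 3 in protic media, instead of opening to 4.
- The fallback sets out from 2 and comes back to the route at 6.
- It replaces the isocyanide carbanion with the trichloromethyl anion as the carboxyl-anion equivalent.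
- CHCl3 and DBU at rt add to 2 to give racemic 2,2,2-trichloro-1-(3,5-diiodo-4-methoxyphenyl)ethanol F1.
- A reductive Jocic reaction (NaBH4, NaOH, t-BuOH, 55 °C) turns it into 2-(3,5-diiodo-4-methoxyphenyl)acetic acid F2.
- CDI in THF gives 1-[(3,5-diiodo-4-methoxyphenyl)acetyl]imidazole F3, and aqueous NH3 converts this into 6.

**Risk 2: step 2, hydration in the crude alkaline mixture (5 to 6).**
- Failure mode: the benzylic carbanion of 5 may be oxidised, or the amide may be hydrolysed further.
- The fallback sets out from 5 and comes back to the route at 6. Here 5 is isolated by aqueous work-up after the methanol reflux.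
- It avoids both oxidant and base by going through solvolysis and ammonolysis.
- Anhydrous HCl in MeOH/Et2O at 0 °C gives methyl 2-(3,5-diiodo-4-methoxyphenyl)acetimidate hydrochloride F4 (Pinner reaction).
- Water at rt converts it into methyl 2-(3,5-diiodo-4-methoxyphenyl)acetate F5.
- 7 M NH3 in MeOH in a sealed tube at 50 °C gives 6.

**Risk 3: step 1, O-methylation.**
- Failure mode: the phenoxide is weakly nucleophilic and flanked by two iodines, so alkylation may stall.
- The fallback sets out from 1 and comes back to the route at 2.
- It uses the high acidity of 1 rather than its nucleophilicity towards an alkyl halide.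
- A Mitsunobu reaction with MeOH, PPh3 and DIAD in THF at 0 °C to rt activates methanol as its oxyphosphonium salt, and 1 serves as the acidic partner.
- No new compound lies on this path.

## Further compounds
F1 | step 2 | 2,2,2-trichloro-1-(3,5-diiodo-4-methoxyphenyl)ethanol (racemic) | COc1c(I)cc(C(O)C(Cl)(Cl)Cl)cc1I
F2 | step 2 | 2-(3,5-diiodo-4-methoxyphenyl)acetic acid | COc1c(I)cc(CC(=O)O)cc1I
F3 | step 2 | 1-[(3,5-diiodo-4-methoxyphenyl)acetyl]imidazole | COc1c(I)cc(CC(=O)n2ccnc2)cc1I
F4 | step 2 | methyl 2-(3,5-diiodo-4-methoxyphenyl)acetimidate hydrochloride | COc1c(I)cc(CC(=N)OC)cc1I.Cl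
F5 | step 2 | methyl 2-(3,5-diiodo-4-methoxyphenyl)acetate | COc1c(I)cc(CC(=O)OC)cc1I
F0 | step 1 | none | none
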